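**Retrosynthetic overview**
1. Squalene-type numbering C1–C24 is used (exocyclic CH2 on C6, isopropenyl carbon C23, epoxide C10–C11). The last disconnection is C12–C13: the α-sulfonyl carbanion of the C13–C24 half is alkylated by the primary triflate of a C1–C12 2,3-epoxy alcohol, and the sulfone is then removed.
2. The only ring, the epoxide, is closed on the C1–C12 half before the union, by chiral-phosphate-directed iminium epoxidation of the C12 enal, the only conjugated alkene of the three present.
3. C8–C9 and C20–C21 come from copper-catalysed coupling of chiral homoallylic Grignard reagents with (E)-allylic bromides, made by SeO2 oxidation of prenyl acetate and of geranyl phenyl sulfone.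
4. C7 and C22 (each with its CH2 neighbour, C8 and C21) come from a new chiral-phosphoric-acid-catalysed allylboration of formaldehyde, using allylboronates from 1,4-hydroboration of myrcene and isoprene.

Assumption: the SMILES is read as (7R,10R,11R,22S) with both trisubstituted chain alkenes E; where the sense of induction of a phosphate catalyst is quoted, it is carried over from the closest known model and is fixed in practice by the choice of catalyst enantiomer.

**Route**

Step 1
Reactants: 1 myrcene
Product: 2 2-[(2E)-2-ethylidene-6-methylhept-5-en-1-yl]-4,4,5,5-tetramethyl-1,3,2-dioxaborolane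
Conditions: HBpin (1.1 equiv), FeCl2 (4 mol %), N-aryl 2-iminopyridine ligand (4 mol %), Mg (10 mol %), Et2O, 23 °C
Reagents that add atoms: pinacolborane CC1(C)OBOC1(C)C
Why: Known iron-catalysed 1,4-hydroboration of a 2-substituted 1,3-diene; H goes to the vinyl CH2 and boron to the CH2 on the substituted carbon through an s-cis diene complex, so the new methyl lies cis to CH2B and the remote trisubstituted alkene is untouched.

Step 2
Reactants: 2 myrcene-derived allylboronate; 3 formaldehyde
Product: 5 (2S)-2,7-dimethyl-3-methylideneoct-6-en-1-ol, via pinacol borate ester 4 (not isolated)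
Conditions: (R)-TRIP [3,3'-bis(2,4,6-triisopropylphenyl)-BINOL hydrogen phosphate] (5 mol %), monomeric CH2O (1.5 equiv, cold THF solution, syringe pump), toluene, 4 Å MS, –78 → –45 °C; then aq. NaHCO3
Reagents that add atoms: none
Why: Proposed new method: chiral-phosphoric-acid-catalysed allylboration of formaldehyde in which the stereocentre is created on the allyl partner alone; the acid OH hydrogen-bonds to a boronate oxygen and its P=O to a formyl C–H, holding CH2O in one of the two mirror-image six-membered chair transition states, so that C–C bonding at the γ-carbon (complete SE2' regiochemistry, which also creates the exocyclic methylene) occurs on one alkene face and sets C7 as the (S)-alcohol, provided the catalysed path outruns the uncatalysed addition (low temperature, slow CH2O feed); the closest known reaction type is the TRIP-catalysed allyl- and crotylboration of ordinary aldehydes with pinacol boronates, from which the sense of induction is carried over.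

Step 3
Reactants: 5 (S)-homoallylic alcohol
Product: 6 (7S)-8-bromo-2,7-dimethyl-6-methylideneoct-2-ene
Conditions: CBr4, PPh3, CH2Cl2, 0 °C
Reagents that add atoms: carbon tetrabromide BrC(Br)(Br)Br
Why: Appel reaction at the primary alcohol (SN2 on the alkoxyphosphonium ion); the stereocentre is one carbon away and is not touched.

Step 4
Reactants: 7 prenyl acetate
Product: 8 (2E)-4-hydroxy-3-methylbut-2-en-1-yl acetate
Conditions: SeO2 (0.3 equiv), t-BuOOH (2 equiv), salicylic acid (cat.), CH2Cl2, 23 °C
Reagents that add atoms: tert-butyl hydroperoxide CC(C)(C)OO; selenium dioxide O=[Se]=O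
Why: SeO2/t-BuOOH allylic oxidation (ene reaction then [2,3] shift) hydroxylates only the methyl trans to the chain and gives the (E)-allylic alcohol.

Step 5
Reactants: 8 (E)-hydroxy acetate
Product: 9 (2E)-4-bromo-3-methylbut-2-en-1-yl acetate
Conditions: CBr4, PPh3, CH2Cl2, –20 → 0 °C
Reagents that add atoms: carbon tetrabromide BrC(Br)(Br)Br
Why: Appel bromination of the primary allylic alcohol, which at low temperature proceeds without allylic shift or loss of the E geometry.

Step 6
Reactants: 6 (S)-bromide; 9 (E)-bromo acetate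
Product: 12 (2E,6R)-3,6,11-trimethyl-7-methylidenedodeca-2,10-dien-1-ol, via Grignard reagent 10 (not isolated), via allylic acetate 11 (not isolated)
Conditions: 6, Mg, THF, 0 → 23 °C; add to 9 + Li2CuCl4 (3 mol %), THF, –78 → –20 °C; then MeOH, K2CO3 (0.5 equiv), 23 °C
Reagents that add atoms: none
Why: Kochi-type copper-catalysed Grignard coupling displaces the primary allylic bromide directly (SN2, E alkene kept, acetate inert at low temperature), and base-catalysed transesterification in the same flask frees the allylic alcohol; the stereocentre is β to magnesium and is not involved.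

Step 7
Reactants: 12 allylic alcohol
Product: 13 (2E,6R)-3,6,11-trimethyl-7-methylidenedodeca-2,10-dienal
Conditions: TEMPO (10 mol %), PhI(OAc)2 (1.1 equiv), CH2Cl2, 23 °C
Reagents that add atoms: none
Why: Oxoammonium (TEMPO/PhI(OAc)2) oxidation of the allylic alcohol stops at the enal, does not isomerise the 2E alkene and leaves the two isolated alkenes alone.

Step 8
Reactants: 13 enal
Product: 15 [(2R,3R)-3-[(3R)-3,8-dimethyl-4-methylidenenon-7-en-1-yl]-3-methyloxiran-2-yl]methanol, via epoxy aldehyde 14 (not isolated)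
Conditions: bis[3,5-bis(trifluoromethyl)benzyl]ammonium (S)-TRIP phosphate (10 mol %), t-BuOOH (1.2 equiv), t-BuOMe, 23 °C; then MeOH, NaBH4, 0 °C
Reagents that add atoms: tert-butyl hydroperoxide CC(C)(C)OO
Why: Known asymmetric counteranion-directed iminium epoxidation of β,β-disubstituted enals; t-BuOOH adds to the iminium ion paired with the chiral phosphate and the enamine closes the ring, which forms the oxirane and sets C10 and C11 (trans, from the E enal) at the conjugated alkene only, and NaBH4 then reduces the epoxy aldehyde in the same flask.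

Step 9
Reactants: 16 geranyl bromide
Product: 17 {[(2E)-3,7-dimethylocta-2,6-dien-1-yl]sulfonyl}benzene
Conditions: PhSO2Na (1.2 equiv), DMF, 23 °C
Reagents that add atoms: sodium benzenesulfinate [Na+].[O-]S(=O)c1ccccc1
Why: SN2 S-alkylation of the sulfinate at the primary allylic bromide with the E geometry retained.

Step 10
Reactants: 17 geranyl phenyl sulfone
Product: 18 (2E,6E)-2,6-dimethyl-8-(phenylsulfonyl)octa-2,6-dien-1-ol
Conditions: SeO2 (0.3 equiv), t-BuOOH (2 equiv), salicylic acid (cat.), CH2Cl2, 23 °C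
Reagents that add atoms: tert-butyl hydroperoxide CC(C)(C)OO; selenium dioxide O=[Se]=O
Why: The same allylic oxidation; the terminal prenyl alkene reacts because the 2,3-alkene is deactivated by the allylic sulfone, and only its (E)-methyl is hydroxylated.

Step 11
Reactants: 18 hydroxy sulfone
Product: 19 {[(2E,6E)-8-bromo-3,7-dimethylocta-2,6-dien-1-yl]sulfonyl}benzene
Conditions: CBr4, PPh3, CH2Cl2, –20 → 0 °C
Reagents that add atoms: carbon tetrabromide BrC(Br)(Br)Br
Why: Appel bromination of the primary allylic alcohol with retention of both E alkenes.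

Step 12
Reactants: 20 isoprene
Product: 21 4,4,5,5-tetramethyl-2-[(2Z)-2-methylbut-2-en-1-yl]-1,3,2-dioxaborolane
Conditions: HBpin (1.0 equiv), FeCl2 (4 mol %), N-aryl 2-iminopyridine ligand (4 mol %), Mg (10 mol %), Et2O, 0 → 23 °C
Reagents that add atoms: pinacolborane CC1(C)OBOC1(C)C
Why: The same known 1,4-hydroboration as in step 1; boron ends on the CH2 next to the methyl-bearing carbon and the new methyl lies cis to CH2B.

Step 13
Reactants: 21 isoprene-derived allylboronate; 3 formaldehyde
Product: 23 (2R)-2,3-dimethylbut-3-en-1-ol, via pinacol borate ester 22 (not isolated)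
Conditions: (S)-TRIP (5 mol %), monomeric CH2O (1.5 equiv, cold THF solution, syringe pump), toluene, 4 Å MS, –78 → –45 °C; then aq. NaHCO3
Reagents that add atoms: none
Why: Proposed new method: the same phosphoric-acid-catalysed allylboration of formaldehyde as in step 2 (catalyst-bound six-membered chair transition state, γ-selective C–C bond formation, closest known reaction type the TRIP-catalysed crotylboration of ordinary aldehydes), run with the enantiomeric acid so that the γ-carbon becomes the (R)-alcohol, the future C22.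

Step 14
Reactants: 23 (R)-homoallylic alcohol
Product: 24 (3R)-4-bromo-2,3-dimethylbut-1-ene
Conditions: PPh3, NBS, CH2Cl2, –20 → 0 °C; distil
Reagents that add atoms: N-bromosuccinimide O=C1CCC(=O)N1Br
Why: Appel-type bromination through an alkoxyphosphonium ion; the by-products are involatile, so the volatile bromide distils clean, and the stereocentre is untouched.

Step 15
Reactants: 24 (R)-bromide; 19 bromo sulfone
Product: 26 {[(2E,6E,10S)-3,7,10,11-tetramethyldodeca-2,6,11-trien-1-yl]sulfonyl}benzene, via Grignard reagent 25 (not isolated)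
Conditions: 24, Mg, THF, 0 → 23 °C; slow addition to 19 + Li2CuCl4 (3 mol %), THF, –78 → –40 °C
Reagents that add atoms: none
Why: Kochi-type copper-catalysed SN2 coupling at the primary allylic bromide, with the Grignard reagent fed slowly at –78 °C so that coupling outruns deprotonation of the allylic sulfone.

Step 16
Reactants: 15 epoxy alcohol; 26 C13–C24 sulfone
Product: 30 (2R,3R)-2-[(3R)-3,8-dimethyl-4-methylidenenon-7-en-1-yl]-2-methyl-3-[(3E,7E,11S)-4,8,11,12-tetramethyl-2-(phenylsulfonyl)trideca-3,7,12-trien-1-yl]oxirane, via lithium alkoxide 27 (not isolated), via epoxy triflate 28 (not isolated), via lithiated sulfone 29 (not isolated)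
Conditions: 15, n-BuLi (1.0 equiv), Et2O, –78 °C; Tf2O (0.98 equiv), –78 °C; cannulate into 29 [from 26, n-BuLi (1.0 equiv), THF/DMPU, –78 °C]; –78 → –50 °C
Reagents that add atoms: none
Why: Sulfone-anion alkylation (Biellmann-type coupling); the soft α-sulfonyl allyl anion displaces the primary triflate at its α-carbon faster than it can open the hindered trisubstituted epoxide, so C10 and C11 are untouched, and the new sulfone-bearing centre is an unselective mixture that is erased in the next step.

Step 17
Reactants: 30 epoxy sulfone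
Product: 31 (2R,3R)-2-[(3R)-3,8-dimethyl-4-methylidenenon-7-en-1-yl]-2-methyl-3-[(3E,7E,11S)-4,8,11,12-tetramethyltrideca-3,7,12-trien-1-yl]oxirane
Conditions: PdCl2(dppp) (5 mol %), LiEt3BH (2.2 equiv), THF, –20 → 0 °C
Reagents that add atoms: none
Why: Palladium-catalysed hydride displacement of an allylic sulfone through a π-allyl complex, hydride arriving at the carbon that carried sulfur so that the position and E geometry of the alkene are kept; the hindered trisubstituted epoxide is expected to survive brief exposure at or below 0 °C.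

**Compound list**
1 | myrcene (7-methyl-3-methylideneocta-1,6-diene) | C=CC(=C)CCC=C(C)C | starting material
2 | 2-[(2E)-2-ethylidene-6-methylhept-5-en-1-yl]-4,4,5,5-tetramethyl-1,3,2-dioxaborolane (new CH3 cis to CH2B) | C/C=C(\CB1OC(C)(C)C(C)(C)O1)CCC=C(C)C | intermediate
3 | formaldehyde | C=O | starting material
4 | 2-{[(2S)-2,7-dimethyl-3-methylideneoct-6-en-1-yl]oxy}-4,4,5,5-tetramethyl-1,3,2-dioxaborolane | C=C(CCC=C(C)C)[C@H](C)COB1OC(C)(C)C(C)(C)O1 | intermediate (not isolated)
5 | (2S)-2,7-dimethyl-3-methylideneoct-6-en-1-ol | C=C(CCC=C(C)C)[C@H](C)CO | intermediate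
6 | (7S)-8-bromo-2,7-dimethyl-6-methylideneoct-2-ene | C=C(CCC=C(C)C)[C@H](C)CBr | intermediate
7 | prenyl acetate (3-methylbut-2-en-1-yl acetate) | CC(=O)OCC=C(C)C | starting material
8 | (2E)-4-hydroxy-3-methylbut-2-en-1-yl acetate | CC(=O)OC/C=C(\C)CO | intermediate
9 | (2E)-4-bromo-3-methylbut-2-en-1-yl acetate | CC(=O)OC/C=C(\C)CBr | intermediate
10 | bromo[(2S)-2,7-dimethyl-3-methylideneoct-6-en-1-yl]magnesium | C=C(CCC=C(C)C)[C@H](C)C[Mg]Br | intermediate (not isolated)
11 | (2E,6R)-3,6,11-trimethyl-7-methylidenedodeca-2,10-dien-1-yl acetate | C=C(CCC=C(C)C)[C@H](C)CC/C(C)=C/COC(C)=O | intermediate (not isolated)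
12 | (2E,6R)-3,6,11-trimethyl-7-methylidenedodeca-2,10-dien-1-ol | C=C(CCC=C(C)C)[C@H](C)CC/C(C)=C/CO | intermediate
13 | (2E,6R)-3,6,11-trimethyl-7-methylidenedodeca-2,10-dienal | C=C(CCC=C(C)C)[C@H](C)CC/C(C)=C/C=O | intermediate
14 | (2S,3R)-3-[(3R)-3,8-dimethyl-4-methylidenenon-7-en-1-yl]-3-methyloxirane-2-carbaldehyde | C=C(CCC=C(C)C)[C@H](C)CC[C@@]1(C)O[C@@H]1C=O | intermediate (not isolated)
15 | [(2R,3R)-3-[(3R)-3,8-dimethyl-4-methylidenenon-7-en-1-yl]-3-methyloxiran-2-yl]methanol | C=C(CCC=C(C)C)[C@H](C)CC[C@@]1(C)O[C@@H]1CO | intermediate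
16 | geranyl bromide ((2E)-1-bromo-3,7-dimethylocta-2,6-diene) | BrC/C=C(\C)CCC=C(C)C | starting material
17 | {[(2E)-3,7-dimethylocta-2,6-dien-1-yl]sulfonyl}benzene | O=S(=O)(C/C=C(\C)CCC=C(C)C)c1ccccc1 | intermediate
18 | (2E,6E)-2,6-dimethyl-8-(phenylsulfonyl)octa-2,6-dien-1-ol | O=S(=O)(C/C=C(\C)CC/C=C(\C)CO)c1ccccc1 | intermediate
19 | {[(2E,6E)-8-bromo-3,7-dimethylocta-2,6-dien-1-yl]sulfonyl}benzene | O=S(=O)(C/C=C(\C)CC/C=C(\C)CBr)c1ccccc1 | intermediate
20 | isoprene (2-methylbuta-1,3-diene) | C=CC(C)=C | starting material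
21 | 4,4,5,5-tetramethyl-2-[(2Z)-2-methylbut-2-en-1-yl]-1,3,2-dioxaborolane (new CH3 cis to CH2B) | C/C=C(/C)CB1OC(C)(C)C(C)(C)O1 | intermediate
22 | 2-{[(2R)-2,3-dimethylbut-3-en-1-yl]oxy}-4,4,5,5-tetramethyl-1,3,2-dioxaborolane | CC1(C)OB(OC[C@H](C)C(C)=C)OC1(C)C | intermediate (not isolated)
23 | (2R)-2,3-dimethylbut-3-en-1-ol | OC[C@H](C)C(C)=C | intermediate
24 | (3R)-4-bromo-2,3-dimethylbut-1-ene | BrC[C@H](C)C(C)=C | intermediate
25 | bromo[(2R)-2,3-dimethylbut-3-en-1-yl]magnesium | Br[Mg]C[C@H](C)C(C)=C | intermediate (not isolated)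
26 | {[(2E,6E,10S)-3,7,10,11-tetramethyldodeca-2,6,11-trien-1-yl]sulfonyl}benzene | O=S(=O)(C/C=C(\C)CC/C=C(\C)CC[C@H](C)C(C)=C)c1ccccc1 | intermediate
27 | lithium [(2R,3R)-3-[(3R)-3,8-dimethyl-4-methylidenenon-7-en-1-yl]-3-methyloxiran-2-yl]methanolate | C=C(CCC=C(C)C)[C@H](C)CC[C@@]1(C)O[C@@H]1C[O-].[Li+] | intermediate (not isolated)
28 | [(2R,3R)-3-[(3R)-3,8-dimethyl-4-methylidenenon-7-en-1-yl]-3-methyloxiran-2-yl]methyl trifluoromethanesulfonate | C=C(CCC=C(C)C)[C@H](C)CC[C@@]1(C)O[C@@H]1COS(=O)(=O)C(F)(F)F | intermediate (not isolated)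
29 | lithium salt of sulfone 26, carbanion at the carbon bearing sulfur | [Li+].O=S(=O)([CH-]/C=C(\C)CC/C=C(\C)CC[C@H](C)C(C)=C)c1ccccc1 | intermediate (not isolated)
30 | (2R,3R)-2-[(3R)-3,8-dimethyl-4-methylidenenon-7-en-1-yl]-2-methyl-3-[(3E,7E,11S)-4,8,11,12-tetramethyl-2-(phenylsulfonyl)trideca-3,7,12-trien-1-yl]oxirane (both epimers at the sulfone carbon) | C=C(CCC=C(C)C)[C@H](C)CC[C@@]1(C)O[C@@H]1CC(/C=C(\C)CC/C=C(\C)CC[C@H](C)C(C)=C)S(=O)(=O)c1ccccc1 | intermediate
31 | (2R,3R)-2-[(3R)-3,8-dimethyl-4-methylidenenon-7-en-1-yl]-2-methyl-3-[(3E,7E,11S)-4,8,11,12-tetramethyltrideca-3,7,12-trien-1-yl]oxirane | C=C(CCC=C(C)C)[C@H](C)CC[C@@]1(C)O[C@@H]1CC/C=C(\C)CC/C=C(\C)CC[C@H](C)C(=C)C | target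

**Step count and risks**
Total: 17 steps. Longest linear sequence: 8 steps (1, 2, 3, 6, 7, 8, 16, 17, from myrcene).

Most likely to fail:

1. Step 2 (the new reaction). Formaldehyde has no substituent to help the catalyst tell the two chair transition states apart, it is electrophilic enough for an uncatalysed background addition, and it oligomerises. The fallback uses the established TRIP-catalysed crotylboration of an ordinary aldehyde, sets out from 2 and comes back at 5. Boronate 2 and (tert-butyldimethylsilyloxy)acetaldehyde with (R)-TRIP (5 mol %, toluene, –30 °C) give the borate adduct 2-{[(2R,3S)-1-[(tert-butyldimethylsilyl)oxy]-3,8-dimethyl-4-methylidenenon-7-en-2-yl]oxy}-4,4,5,5-tetramethyl-1,3,2-dioxaborolane F1. Work-up hydrolyses it to the syn alcohol (2R,3S)-1-[(tert-butyldimethylsilyl)oxy]-3,8-dimethyl-4-methylidenenon-7-en-2-ol F2. TBAF in THF gives (2R,3S)-3,8-dimethyl-4-methylidenenon-7-ene-1,2-diol F3. NaIO4 (THF/pH 7 buffer, 0 °C) cleaves the diol to (2S)-2,7-dimethyl-3-methylideneoct-6-enal F4, which is not stored but reduced in the same flask with NaBH4 to 5.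

2. Step 13 (the same new reaction on the smaller boronate, with a volatile product). It carries the same hazards as step 2. The fallback is the same known chemistry, sets out from 21 and comes back at 23. Boronate 21 and (tert-butyldimethylsilyloxy)acetaldehyde with (S)-TRIP give the borate adduct 2-{[(2S,3R)-1-[(tert-butyldimethylsilyl)oxy]-3,4-dimethylpent-4-en-2-yl]oxy}-4,4,5,5-tetramethyl-1,3,2-dioxaborolane F5, hydrolysed to (2S,3R)-1-[(tert-butyldimethylsilyl)oxy]-3,4-dimethylpent-4-en-2-ol F6. TBAF gives (2S,3R)-3,4-dimethylpent-4-ene-1,2-diol F7. NaIO4 gives (2R)-2,3-dimethylbut-3-enal F8, reduced at once with NaBH4 to 23.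

3. Step 8 (epoxidation). The amine catalyst can scramble the E/Z geometry of the β,β-disubstituted enal through its dienamine, which would erode the trans selectivity, and the ee on a fully aliphatic enal may be only moderate. The fallback sets out from 12 and comes back at 15, leaving out 13 and 14. It is a Sharpless asymmetric epoxidation: Ti(OiPr)4 (10 mol %), D-(–)-diethyl tartrate (12 mol %), t-BuOOH, 4 Å MS, CH2Cl2, –20 °C. It is stereospecific for the E alkene, reacts only at the allylic-alcohol alkene, and makes no compound outside the list (F0).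

**Further compounds**
F1 | step 2 | 2-{[(2R,3S)-1-[(tert-butyldimethylsilyl)oxy]-3,8-dimethyl-4-methylidenenon-7-en-2-yl]oxy}-4,4,5,5-tetramethyl-1,3,2-dioxaborolane | C=C(CCC=C(C)C)[C@H](C)[C@@H](OB1OC(C)(C)C(C)(C)O1)CO[Si](C)(C)C(C)(C)C
F2 | step 2 | (2R,3S)-1-[(tert-butyldimethylsilyl)oxy]-3,8-dimethyl-4-methylidenenon-7-en-2-ol | C=C(CCC=C(C)C)[C@H](C)[C@@H](O)CO[Si](C)(C)C(C)(C)C
F3 | step 2 | (2R,3S)-3,8-dimethyl-4-methylidenenon-7-ene-1,2-diol | C=C(CCC=C(C)C)[C@H](C)[C@@H](O)CO
F4 | step 2 | (2S)-2,7-dimethyl-3-methylideneoct-6-enal | C=C(CCC=C(C)C)[C@H](C)C=O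
F5 | step 13 | 2-{[(2S,3R)-1-[(tert-butyldimethylsilyl)oxy]-3,4-dimethylpent-4-en-2-yl]oxy}-4,4,5,5-tetramethyl-1,3,2-dioxaborolane | CC(C)(C)[Si](C)(C)OC[C@@H](OB1OC(C)(C)C(C)(C)O1)[C@H](C)C(C)=C
F6 | step 13 | (2S,3R)-1-[(tert-butyldimethylsilyl)oxy]-3,4-dimethylpent-4-en-2-ol | CC(C)(C)[Si](C)(C)OC[C@@H](O)[C@H](C)C(C)=C
F7 | step 13 | (2S,3R)-3,4-dimethylpent-4-ene-1,2-diol | OC[C@@H](O)[C@H](C)C(C)=C
F8 | step 13 | (2R)-2,3-dimethylbut-3-enal | O=C[C@H](C)C(C)=C
F0 | step 8 | none | none
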